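**Design of a synthesis of CNP0125425.2 (compound 34) by carbene–alkyne–CO benzannulation on the ether oxygen**

## The problem

Compound 34 joins two 2-(2-phenylethyl)chromones through one oxygen: O6′ of an aromatic 7′-methoxychromone is bonded to C8 of a 5,6,7,8-tetrahydrochromone that carries free hydroxyls on C5, C6 and C7. The carbocycle holds four contiguous stereocentres, (5S,6R,7S,8S), with O5, O7 and O8 on one face and O6 on the other (5,6-trans, 6,7-trans, 7,8-cis). The 7,8-cis pair is the natural controller: once it is in place, an oxirane can be put on C5=C6 anti to it and opened at allylic C5 with inversion, which fixes C6 and C5 in the required sense. The bond that resists ordinary methods is C8–O6′. C8 is secondary and flanked by the C7 carbinol and the pyranone carbon C8a, so displacement there competes with elimination towards an aromatic chromone and would also invert the centre. The polyol ring is sensitive: loss of water aromatises it, C5–O is allylic to the vinylogous ester and can ionise in strong acid, and both γ-pyranone carbonyls accept hard nucleophiles. What allows a detour around the etherification is ring A′, a hydroquinone monoether with O6′ para to the pyranone oxygen on C8a′ and ortho to the methoxy group on C7′, hydrogen on C5′ and C8′, and the acyl carbon on C4a′. This is the pattern formed when a chromium alkoxy(alkenyl)carbene, an alkyne and one CO combine to a 4-alkoxyphenol, the alkoxy oxygen of the carbene ending as O6′.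

## Retrosynthesis

**Last protecting groups (34 ⇐ 33 ⇐ 32).** The C–O bonds cut are those of the butane-2,3-diacetal (BDA) on O6/O7 and of the 2-naphthylmethyl (NAP) ether on O5. These two groups are chosen because each is installed by the step that differentiates the oxygens (see below). The forward steps are DDQ, then brief aqueous trifluoroacetic acid; neither touches the C8–O6′ ether, whose ionisation is disfavoured.

**Pyranone of the aromatic half (32 ⇐ 30 ⇐ 29 ⇐ 27 + 9).** O1′–C2′ and C3′–C4′ are cut. Ynone 30 closes 6-endo through its diethylamine adduct 31. Compound 30 comes from salicylaldehyde 27 and 4-phenylbut-1-yne 9 by addition of the alkynylmagnesium bromide 28 (giving carbinol 29) and MnO2 oxidation. The neighbouring Claisen route from an acetophenone was set aside: the annulation below delivers C4′ at the aldehyde level simply through the choice of alkyne, and alkyne 9 also serves the other chromone. Compound 27 is ten carbons simpler than 32. The forward reaction must pick the aldehyde over the γ-pyranone, which is why the magnesium acetylide is preferred to a lithium acetylide at this stage.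

**Ring A′ (27 ⇐ 26 ⇐ 23 + 24).** Aldehyde 27 is the hydrolysis product of acetal 26. Compound 26 is cut through C5′–C6′, C4a′–C8a′ and C8′–C8a′ into carbene complex 23, 3,3-diethoxyprop-1-yne 24 and one CO ligand. The obvious neighbours are a cut at C8–O6′ (SN2 or Mitsunobu, with inversion and elimination) or at O6′–C6′ (arylation of a hindered alcohol with an electron-rich arene). The benzannulation avoids both because the oxygen on C8 never leaves: it is the hydroxyl oxygen of the starting diol. The forward reaction must insert the terminal alkyne with the acetal carbon next to the phenol carbon and must favour CO insertion.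

**Carbene complex (23 ⇐ 21 + 16; 21 ⇐ 17 + 18).** The O8–C(carbene) bond is cut. Alcohol 16 captures the acetoxycarbene 22, generated from tetramethylammonium acyl chromate 21. Compound 21 is made from Cr(CO)6 (18) and 1-methoxyvinyllithium 19 (from methyl vinyl ether 17) via lithium salt 20. This is an acyl-type substitution at the carbene carbon, so C8 keeps its configuration. Only one hydroxyl of 16 may be free.

**Pyranone of the tetrahydrochromone (16 ⇐ 15 ⇐ 14 ⇐ 13 ⇐ 8 + 11).** After the silyl ether on O8 is removed (15), O1–C2 and C4–C4a are cut. The enolised 2-alkynoyl ketone 14 closes 6-endo, and 14 is the oxidation product of aldol 13, made from the C4a enolate 12 of ketone 8 and 5-phenylpent-2-ynal 11 (from 9 via 10). A triketone cyclodehydration would need acid and a longer acylating agent.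

**Ketone from bromide (8 ⇐ 7 ⇐ 6).** C8a–O replaces C8a–Br by Miyaura borylation and perborate oxidation. The bromine of the starting material marks exactly the carbon that must become the enol-ether carbon C8a, next to the cis-diol.

**Telling O8 from O7 (6 ⇐ 5 ⇐ 4).** In the C6/C7/C8 triol, the diacetal forms on the trans-diequatorial C6/C7 pair and leaves the allylic, cis C8 hydroxyl free (5). This is the same selectivity that separates the trans from the cis diol in shikimate-type triols. A silyl ether on O8 (6) then protects it through the enolate and oxidation chemistry.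

**Stereotriad (4 ⇐ 3 ⇐ 2 ⇐ 1).** The C5–O and C6–O bonds are cut back to oxirane 3 and diene acetonide 2 of (1S,2S)-3-bromocyclohexa-3,5-diene-1,2-diol 1. Epoxidation anti to the dioxolane and opening at allylic C5 by 2-naphthylmethanol set C6 and C5 and protect O5 in the same step.

## Roads not taken

**Alternative 1: enzymatic cis-dihydroxylation of the intact chromone.**
- Cut: the C7–O and C8–O bonds are made on 2-(2-phenylethyl)chromone A1 by an arene dioxygenase of the naphthalene dioxygenase type, giving the (7S,8S)-dihydrodiol A2.
- Merits: the pyranone is present from the start, so the five steps spent here on turning a vinyl bromide into the fused pyranone would be saved. The stereochemical logic afterwards (anti-epoxidation of C5=C6, trans opening at C5) is the same as in the chosen plan.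
- Weak points: acceptance of A1 by the enzyme, the site of attack (C7–C8 against C5–C6) and the absolute sense are all open. A2 is a styrene-type dihydrodiol that dehydrates readily to a hydroxychromone. A fermentation has to be developed before any chemistry starts.
- Comparison: A2 would still need O7 told from O8 and the ether built, so it is an alternative source of alcohol 16, not of the key bond. On step count it is conceded to be better if the biotransformation works. The chosen plan sets against it a purchasable, enantiopure diol 1 whose bromine fixes the regiochemistry and whose chemistry is predictable.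

**Alternative 2: catalytic asymmetric epoxidation of a masked ortho-quinone.**
- Cut: the C5–O and C6–O bonds are made on the achiral 8,8-dimethoxy-7-oxo dienone A3 by a hydroperoxide under a chiral cinchona ammonium phase-transfer catalyst, giving epoxide A4.
- Merits: no chiral-pool material, a catalytic enantio-determining step and a short approach from an aromatic chromone.
- Weak points: A4 carries only two of the four centres. C7 (ketone) and C8 (ketal, then ketone) must each be reduced with the correct facial sense next to a labile epoxy ketone. The epoxide must then be opened trans at C5. Dienones of this kind dimerise readily. The enantioselectivity on a cross-conjugated chromone dienone is unproven.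
- Comparison: it is more elegant in principle and avoids stoichiometric chromium in the carbocycle synthesis, but it sets stereocentres by three separate reagent-controlled events. The chosen plan buys two centres and derives the other two by substrate control. Alternative 2 also leaves the hindered ether unsolved.

**Alternative 3: carbocyclisation of an L-fucose derivative.**
- Cut: the C4a–C5 bond is made by a 6-enolexo aldol of the 1,5-keto aldehyde A6, which is derived from L-fucose A5 and already carries the aromatic chromone on the oxygen that becomes O8. The product is hydroxy ketone A7.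
- Merits: C6, C7 and C8 come from the sugar. The ether is made early on a robust pyranoside hydroxyl, which is as good an answer to the hindered ether as the chosen plan gives, and no chromium is needed.
- Weak points: the early ether still requires O-arylation of an axial secondary hydroxyl with a non-activated, electron-rich arene. In A6 and A7 the aryloxy group sits α to a ketone, so enolisation towards C8 threatens epimerisation and β-elimination of the C7 ether. The configuration at C5 rests on a reversible aldol. The pyranone must then be built at C4a between a ketone and a retro-aldol-prone carbinol.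
- Comparison: comparable in length. The chosen plan sets against it that C8 is never α to a ketone while it carries the aryl ether, that C5 is set by an SN2 opening and not by an equilibrium, and that the aryl ring is grown on the oxygen, not coupled to it.

Key step: step 13

## Route

Remark on the chemistry: the carbocycle is numbered as in 34 (C4a, C5–C8, C8a) in every intermediate and primed numbers refer to the aromatic chromone. NAP is 2-naphthylmethyl, BDA is the 2,3-dimethoxybutane-2,3-diyl bridge on O6/O7, TBS is tert-butyldimethylsilyl. Diol 1 is assumed to be used as the commercial enantiopure material.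

Step 1
Reactants: 1 (1S,2S)-3-bromocyclohexa-3,5-diene-1,2-diol
Product: 2 (3aS,7aS)-4-bromo-2,2-dimethyl-3a,7a-dihydro-1,3-benzodioxole (O7/O8 acetonide of 1)
Conditions: 2,2-dimethoxypropane, TsOH·H2O (cat.), acetone, 0 °C to rt
Reagents that add atoms: 2,2-dimethoxypropane, COC(C)(C)OC
Why: Acid-catalysed acetonide formation on the cis-diol blocks dehydration to a bromophenol and shields one face of the diene; the diene should be used promptly because it dimerises on standing.

Step 2
Reactants: 2 acetonide
Product: 3 5,6-epoxide of 2 with the oxirane oxygen anti to the dioxolane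
Conditions: mCPBA, NaHCO3, CH2Cl2, 0 °C to rt
Reagents that add atoms: 3-chloroperbenzoic acid, OOC(=O)c1cccc(Cl)c1
Why: Prilezhaev epoxidation should take the more electron-rich, unbrominated double bond from the face opposite the dioxolane, which places the oxirane oxygen on the face that O6 needs.

Step 3
Reactants: 3 vinyl oxirane
Product: 4 5-O-NAP ether with free 6-OH and O7/O8 acetonide (O5 trans to O6 and cis to O7/O8)
Conditions: 2-naphthylmethanol (3 equiv), BF3·OEt2 (cat.), CH2Cl2, −20 °C
Reagents that add atoms: 2-naphthylmethanol, OCc1ccc2ccccc2c1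
Why: Lewis-acid-catalysed opening of a vinyl oxirane by an alcohol should occur at the allylic carbon C5 with inversion, giving the 5,6-trans arrangement and protecting O5 in the same operation.

Step 4
Reactants: 4 NAP ether acetonide
Product: 5 8a-bromo-5-O-NAP-6,7-O-BDA-cyclohex-4a(8a)-en-8-ol (free 8-OH)
Conditions: butane-2,3-dione, HC(OMe)3, camphorsulfonic acid (cat.), MeOH, reflux
Reagents that add atoms: butane-2,3-dione, CC(=O)C(C)=O; methanol, CO
Why: Acidic methanol cleaves the acetonide and the butane-2,3-diacetal then forms under thermodynamic control on the trans-diequatorial C6/C7 diol, as it does in shikimate-type cis/trans triols, leaving the cis allylic 8-OH free; the two acetal carbons are set by the chair with both methoxy groups axial (anomeric effect).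

Step 5
Reactants: 5 allylic alcohol
Product: 6 8-O-TBS ether of 5
Conditions: TBSOTf, 2,6-lutidine, CH2Cl2, −78 to 0 °C
Reagents that add atoms: tert-butyldimethylsilyl triflate, CC(C)(C)[Si](C)(C)OS(=O)(=O)C(F)(F)F
Why: Silylation with the triflate is reliable for a hindered secondary allylic alcohol and gives a group that survives enolate, oxidation and base steps and leaves later with fluoride.

Step 6
Reactants: 6 vinyl bromide
Product: 8 cyclohexanone (C8a=O; C4a methylene; 8-OTBS; 6,7-O-BDA; 5-ONAP), via alkenyl pinacolboronate 7 (not isolated)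
Conditions: B2pin2, PdCl2(PPh3)2 (cat.), PPh3, KOPh, toluene, 50 °C; then NaBO3·4H2O, THF/pH 7 buffer, 0 °C to rt
Reagents that add atoms: sodium perborate NaBO3, [Na+].[O-]OB=O
Why: Miyaura borylation of the alkenyl bromide followed by buffered perborate oxidation of the C–B bond gives the enol and hence the ketone at C8a without base strong enough to epimerise C8 or eliminate the C5 ether.

Step 7
Reactants: 9 4-phenylbut-1-yne
Product: 11 5-phenylpent-2-ynal, via lithium 4-phenylbut-1-yn-1-ide 10 (not isolated)
Conditions: n-BuLi, THF, −78 °C; DMF, −78 to 0 °C; inverse quench into aq. KH2PO4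
Reagents that add atoms: N,N-dimethylformamide, CN(C)C=O
Why: Formylation of a lithium acetylide with DMF is standard, and the buffered inverse quench prevents the liberated amine from adding to the ynal.

Step 8
Reactants: 8 cyclohexanone; 11 5-phenylpent-2-ynal
Product: 13 aldol adduct bearing CH(OH)C≡CCH2CH2Ph on C4a (mixture of diastereomers at C4a and the carbinol carbon), via C4a lithium enolate 12 (not isolated)
Conditions: LiN(iPr)2, THF, −78 °C; then 11, −78 °C; aq. NH4Cl
Reagents that add atoms: none
Why: Kinetic deprotonation should take the unhindered C4a methylene over the silyloxy-bearing methine C8, and lithium enolates add 1,2 to ynals at low temperature; both new centres are destroyed two operations later, so their configuration is irrelevant.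

Step 9
Reactants: 13 aldol adduct
Product: 15 8-O-TBS-5-O-NAP-6,7-O-BDA-2-(2-phenylethyl)-5,6,7,8-tetrahydrochromen-4-one, via enolised 2-alkynoyl ketone 14 (not isolated)
Conditions: Dess–Martin periodinane, NaHCO3, CH2Cl2, 0 °C to rt; crude, K2CO3 (cat.), acetone, rt
Reagents that add atoms: none
Why: Dess–Martin oxidation of a β-hydroxy ketone gives the β-diketone, and in an aprotic medium its enolate oxygen on C8a should add 6-endo-dig to the ynone β-carbon (conjugate addition giving a stabilised allenolate) to close the γ-pyranone.

Step 10
Reactants: 15 silyl ether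
Product: 16 5-O-NAP-6,7-O-BDA-8-hydroxy-2-(2-phenylethyl)-5,6,7,8-tetrahydrochromen-4-one
Conditions: HF·pyridine, THF/pyridine, 0 °C to rt
Reagents that add atoms: none
Why: Buffered fluoride removes the TBS group without touching the diacetal, the NAP ether or the pyranone, and avoids the basic conditions that could deprotonate C8.

Step 11
Reactants: 17 methyl vinyl ether; 18 hexacarbonylchromium Cr(CO)6
Product: 21 tetramethylammonium pentacarbonyl[(1-methoxyvinyl)(oxido)carbene]chromate, via 1-methoxyvinyllithium 19 (not isolated), via lithium acyl chromate 20 (not isolated)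
Conditions: t-BuLi, THF, −65 to 0 °C; Cr(CO)6, Et2O/THF, 0 °C to rt; Me4NBr, H2O
Reagents that add atoms: tetramethylammonium bromide, C[N+](C)(C)C.[Br-]
Why: α-Lithiation of methyl vinyl ether and addition of the vinyllithium to a CO ligand of zerovalent Cr(CO)6 is the standard entry to acyl chromates, and cation exchange gives a storable salt.

Step 12
Reactants: 21 tetramethylammonium acyl chromate; 16 tetrahydrochromone 8-alcohol
Product: 23 pentacarbonyl{(1-methoxyvinyl)[tetrahydrochromon-8-yloxy]carbene}chromium (5-O-NAP and 6,7-O-BDA protected), via acetoxycarbene complex 22 (not isolated)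
Conditions: AcBr, CH2Cl2, −40 °C; then 16, −40 to 0 °C
Reagents that add atoms: none
Why: O-Acylation of the acyl chromate gives an acyloxycarbene that behaves as a mixed anhydride, and the secondary alcohol substitutes at the carbene carbon (addition–elimination), as established for alkoxycarbene complexes of menthol and carbohydrate-type alcohols; C8 is not a reacting centre and keeps its configuration.

Step 13
Reactants: 23 chromium carbene complex; 24 3,3-diethoxyprop-1-yne
Product: 26 2-(diethoxymethyl)-5-methoxy-4-(tetrahydrochromon-8-yloxy)phenol (5-O-NAP and 6,7-O-BDA protected), via tricarbonylchromium arene complex 25 (not isolated)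
Conditions: 24 (3 equiv), THF (degassed), 50 °C; then air, rt, filtration through silica
Reagents that add atoms: none
Why: Thermal loss of one CO from the zerovalent chromium carbene 23 opens a coordination site for alkyne 24, which inserts with its unsubstituted carbon bonded to the carbene carbon (C5′–C6′), so that the acetal-bearing carbon becomes the new carbene carbon. CO insertion at that carbon (C4a′–C8a′) gives a chromium-bound dienylketene. Ring A′ then closes by six-electron electrocyclisation of the dienylketene, the ketene carbon bonding to the vinyl CH2 (C8′–C8a′), and tautomerisation gives the 4-alkoxyphenol as its Cr(CO)3 complex 25, from which air removes the metal. The closest known reaction type is the Dötz benzannulation of alkenyl(alkoxy)carbene chromium complexes with terminal alkynes, including α-alkoxyvinyl complexes and complexes whose alkoxy group derives from a carbohydrate-type secondary alcohol. No stereocentre is formed, and C8 is untouched because its C–O bond is carried through intact from 16. The step needs the alkyne to insert with the acetal carbon next to the phenol carbon, which the size difference between CH(OEt)2 and H on a terminal alkyne secures. It also needs CO insertion to outrun cyclopentannulation, which alkenyl complexes with an electron-rich α-substituent in an ethereal solvent favour.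

Step 14
Reactants: 26 phenol acetal
Product: 27 2-hydroxy-4-methoxy-5-(tetrahydrochromon-8-yloxy)benzaldehyde (5-O-NAP and 6,7-O-BDA protected)
Conditions: pyridinium tosylate (cat.), acetone/H2O, rt
Reagents that add atoms: water, O
Why: A salicylaldehyde diethyl acetal hydrolyses under very mild acid, far below what the cyclic diacetal, the NAP ether or the tetrahydrochromone would notice.

Step 15
Reactants: 27 salicylaldehyde; 9 4-phenylbut-1-yne
Product: 29 propargylic alcohol ArCH(OH)C≡CCH2CH2Ph (mixture of carbinol epimers), via bromomagnesium 4-phenylbut-1-yn-1-ide 28 (not isolated)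
Conditions: 9 (3 equiv), EtMgBr (2.8 equiv), THF, 0 °C to rt; then 27, −20 to 0 °C; aq. NH4Cl
Reagents that add atoms: none
Why: Grignard addition of an alkynylmagnesium bromide to an unprotected salicylaldehyde is a standard entry to ortho-hydroxyaryl propargylic alcohols: the first equivalent deprotonates the phenol and the excess adds to the aldehyde held in the magnesium phenoxide chelate. The magnesium acetylide is less basic towards C8–H and less reactive towards the vinylogous-ester carbonyl of the γ-pyranone than a lithium acetylide, so the aldehyde should be attacked selectively.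

Step 16
Reactants: 29 propargylic alcohol
Product: 30 ortho-hydroxyaryl ynone
Conditions: MnO2 (activated), CH2Cl2, rt
Reagents that add atoms: none
Why: MnO2 oxidises the doubly activated benzylic-propargylic alcohol selectively and leaves the phenol and every other group alone; the carbinol stereocentre disappears.

Step 17
Reactants: 30 ynone
Product: 32 5-O-NAP-6,7-O-BDA derivative of 34 (aromatic chromone complete), via β-diethylaminoenone 31 (not isolated)
Conditions: Et2NH, EtOH, rt to 50 °C
Reagents that add atoms: none
Why: The secondary amine adds conjugatively to the ynone and the phenol then displaces it by addition–elimination at the same carbon, which enforces 6-endo closure to the chromone and excludes the 5-exo aurone pathway.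

Step 18
Reactants: 32 protected bis-chromone
Product: 33 6,7-O-BDA derivative of 34 (free 5-OH)
Conditions: DDQ, CH2Cl2/pH 7 buffer, 0 °C to rt
Reagents that add atoms: none
Why: Oxidative cleavage of a 2-naphthylmethyl ether by DDQ is neutral and should spare the chromones, the methoxyarene and the diacetal; O6 is still protected, so no cyclic naphthylidene acetal can form.

Step 19
Reactants: 33 diacetal
Product: 34 CNP0125425.2, (5S,6R,7S,8S)-5,6,7-trihydroxy-8-{[7-methoxy-4-oxo-2-(2-phenylethyl)-4H-chromen-6-yl]oxy}-2-(2-phenylethyl)-5,6,7,8-tetrahydrochromen-4-one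
Conditions: CF3CO2H/H2O (9:1), 0 °C, short reaction time
Reagents that add atoms: none
Why: Aqueous trifluoroacetic acid is the standard reagent for hydrolysing butane-2,3-diacetals; the C8–O6′ ether cannot ionise readily because a cation at C8 is not stabilised, and cold, brief exposure limits ionisation at C5.

## Compound list

1 | (1S,2S)-3-bromocyclohexa-3,5-diene-1,2-diol | O[C@@H]1C(Br)=CC=C[C@@H]1O | starting material
2 | (3aS,7aS)-4-bromo-2,2-dimethyl-3a,7a-dihydro-1,3-benzodioxole | CC1(C)O[C@@H]2C(Br)=CC=C[C@@H]2O1 | intermediate
3 | 5,6-epoxide of 2, oxirane oxygen anti to the dioxolane | CC1(C)O[C@@H]2C(Br)=C[C@H]3O[C@H]3[C@@H]2O1 | intermediate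
4 | 8a-bromo-cyclohex-4a(8a)-ene with O7/O8 acetonide, 6-OH and 5-O-(2-naphthylmethyl); 5,6-trans, O5 cis to O7/O8 | CC1(C)O[C@@H]2C(Br)=C[C@H](OCc3ccc4ccccc4c3)[C@@H](O)[C@@H]2O1 | intermediate
5 | 8a-bromo-5-O-NAP-6,7-O-(2,3-dimethoxybutane-2,3-diyl)cyclohex-4a(8a)-en-8-ol (acetal methoxy groups axial) | O[C@@H]1C(Br)=C[C@H](OCc2ccc3ccccc3c2)[C@@H](O[C@](C)(OC)[C@@](C)(OC)O4)[C@@H]14 | intermediate
6 | 8-O-TBS ether of 5 | CC(C)(C)[Si](C)(C)O[C@@H]1C(Br)=C[C@H](OCc2ccc3ccccc3c2)[C@@H](O[C@](C)(OC)[C@@](C)(OC)O4)[C@@H]14 | intermediate
7 | alkenyl pinacolboronate (Bpin on C8a in place of Br of 6) | CC(C)(C)[Si](C)(C)O[C@@H]1C(B5OC(C)(C)C(C)(C)O5)=C[C@H](OCc2ccc3ccccc3c2)[C@@H](O[C@](C)(OC)[C@@](C)(OC)O4)[C@@H]14 | intermediate (not isolated)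
8 | cyclohexanone: C8a=O, C4a methylene, 8-OTBS, 6,7-O-BDA, 5-ONAP | CC(C)(C)[Si](C)(C)O[C@@H]1C(=O)C[C@H](OCc2ccc3ccccc3c2)[C@@H](O[C@](C)(OC)[C@@](C)(OC)O4)[C@@H]14 | intermediate
9 | 4-phenylbut-1-yne | C#CCCc1ccccc1 | starting material
10 | lithium 4-phenylbut-1-yn-1-ide | [Li]C#CCCc1ccccc1 | intermediate (not isolated)
11 | 5-phenylpent-2-ynal | O=CC#CCCc1ccccc1 | intermediate
12 | C4a lithium enolate of 8 | CC(C)(C)[Si](C)(C)O[C@@H]1C(O[Li])=C[C@H](OCc2ccc3ccccc3c2)[C@@H](O[C@](C)(OC)[C@@](C)(OC)O4)[C@@H]14 | intermediate (not isolated)
13 | aldol adduct: 8 carrying CH(OH)C≡CCH2CH2Ph on C4a (diastereomer mixture at C4a and carbinol carbon) | CC(C)(C)[Si](C)(C)O[C@@H]1C(=O)C(C(O)C#CCCc5ccccc5)[C@H](OCc2ccc3ccccc3c2)[C@@H](O[C@](C)(OC)[C@@](C)(OC)O4)[C@@H]14 | intermediate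
14 | 2-alkynoyl ketone (β-diketone, largely enolised): 8 carrying C(=O)C≡CCH2CH2Ph on C4a | CC(C)(C)[Si](C)(C)O[C@@H]1C(=O)C(C(=O)C#CCCc5ccccc5)[C@H](OCc2ccc3ccccc3c2)[C@@H](O[C@](C)(OC)[C@@](C)(OC)O4)[C@@H]14 | intermediate (not isolated)
15 | 8-O-TBS-5-O-NAP-6,7-O-BDA-2-(2-phenylethyl)-5,6,7,8-tetrahydrochromen-4-one (configuration as in 34) | CC(C)(C)[Si](C)(C)O[C@@H]1c2oc(CCc3ccccc3)cc(=O)c2[C@H](OCc4ccc5ccccc5c4)[C@@H](O[C@](C)(OC)[C@@](C)(OC)O6)[C@@H]16 | intermediate
16 | 8-hydroxy-5-O-NAP-6,7-O-BDA-2-(2-phenylethyl)-5,6,7,8-tetrahydrochromen-4-one | O[C@@H]1c2oc(CCc3ccccc3)cc(=O)c2[C@H](OCc4ccc5ccccc5c4)[C@@H](O[C@](C)(OC)[C@@](C)(OC)O6)[C@@H]16 | intermediate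
17 | methyl vinyl ether | COC=C | starting material
18 | hexacarbonylchromium, Cr(CO)6 | O=C=[Cr](=C=O)(=C=O)(=C=O)(=C=O)=C=O | starting material
19 | 1-methoxyvinyllithium | [Li]C(=C)OC | intermediate (not isolated)
20 | lithium pentacarbonyl[(1-methoxyvinyl)(oxido)carbene]chromate | C=C(OC)C(O[Li])=[Cr](=C=O)(=C=O)(=C=O)(=C=O)=C=O | intermediate (not isolated)
21 | tetramethylammonium pentacarbonyl[(1-methoxyvinyl)(oxido)carbene]chromate | C=C(OC)C([O-])=[Cr](=C=O)(=C=O)(=C=O)(=C=O)=C=O.C[N+](C)(C)C | intermediate
22 | pentacarbonyl[acetoxy(1-methoxyvinyl)carbene]chromium | C=C(OC)C(OC(C)=O)=[Cr](=C=O)(=C=O)(=C=O)(=C=O)=C=O | intermediate (not isolated)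
23 | pentacarbonyl{(1-methoxyvinyl)[(5-O-NAP-6,7-O-BDA-tetrahydrochromon-8-yl)oxy]carbene}chromium | C=C(OC)C(O[C@@H]1c2oc(CCc3ccccc3)cc(=O)c2[C@H](OCc4ccc5ccccc5c4)[C@@H](O[C@](C)(OC)[C@@](C)(OC)O6)[C@@H]16)=[Cr](=C=O)(=C=O)(=C=O)(=C=O)=C=O | intermediate
24 | 3,3-diethoxyprop-1-yne | C#CC(OCC)OCC | starting material
25 | η6-Cr(CO)3 complex of phenol 26 (written as two components) | Oc1cc(OC)c(O[C@@H]2c3oc(CCc4ccccc4)cc(=O)c3[C@H](OCc5ccc6ccccc6c5)[C@@H](O[C@](C)(OC)[C@@](C)(OC)O7)[C@@H]27)cc1C(OCC)OCC.O=C=[Cr](=C=O)=C=O | intermediate (not isolated)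
26 | 2-(diethoxymethyl)-5-methoxy-4-[(5-O-NAP-6,7-O-BDA-tetrahydrochromon-8-yl)oxy]phenol | Oc1cc(OC)c(O[C@@H]2c3oc(CCc4ccccc4)cc(=O)c3[C@H](OCc5ccc6ccccc6c5)[C@@H](O[C@](C)(OC)[C@@](C)(OC)O7)[C@@H]27)cc1C(OCC)OCC | intermediate
27 | 2-hydroxy-4-methoxy-5-[(5-O-NAP-6,7-O-BDA-tetrahydrochromon-8-yl)oxy]benzaldehyde | Oc1cc(OC)c(O[C@@H]2c3oc(CCc4ccccc4)cc(=O)c3[C@H](OCc5ccc6ccccc6c5)[C@@H](O[C@](C)(OC)[C@@](C)(OC)O7)[C@@H]27)cc1C=O | intermediate
28 | bromomagnesium 4-phenylbut-1-yn-1-ide | Br[Mg]C#CCCc1ccccc1 | intermediate (not isolated)
29 | 1-aryl-5-phenylpent-2-yn-1-ol from 27 (carbinol epimers) | Oc1cc(OC)c(O[C@@H]2c3oc(CCc4ccccc4)cc(=O)c3[C@H](OCc5ccc6ccccc6c5)[C@@H](O[C@](C)(OC)[C@@](C)(OC)O7)[C@@H]27)cc1C(O)C#CCCc1ccccc1 | intermediate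
30 | 1-aryl-5-phenylpent-2-yn-1-one (ortho-hydroxyaryl ynone) | Oc1cc(OC)c(O[C@@H]2c3oc(CCc4ccccc4)cc(=O)c3[C@H](OCc5ccc6ccccc6c5)[C@@H](O[C@](C)(OC)[C@@](C)(OC)O7)[C@@H]27)cc1C(=O)C#CCCc1ccccc1 | intermediate
31 | β-diethylaminoenone from 30 (double-bond geometry not defined) | Oc1cc(OC)c(O[C@@H]2c3oc(CCc4ccccc4)cc(=O)c3[C@H](OCc5ccc6ccccc6c5)[C@@H](O[C@](C)(OC)[C@@](C)(OC)O7)[C@@H]27)cc1C(=O)C=C(CCc1ccccc1)N(CC)CC | intermediate (not isolated)
32 | 5-O-NAP-6,7-O-BDA derivative of 34 | COc1cc2oc(CCc3ccccc3)cc(=O)c2cc1O[C@@H]1c2oc(CCc3ccccc3)cc(=O)c2[C@H](OCc4ccc5ccccc5c4)[C@@H](O[C@](C)(OC)[C@@](C)(OC)O6)[C@@H]16 | intermediate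
33 | 6,7-O-BDA derivative of 34 | COc1cc2oc(CCc3ccccc3)cc(=O)c2cc1O[C@@H]1c2oc(CCc3ccccc3)cc(=O)c2[C@H](O)[C@@H](O[C@](C)(OC)[C@@](C)(OC)O6)[C@@H]16 | intermediate
34 | CNP0125425.2, (5S,6R,7S,8S)-configured dimeric 2-(2-phenylethyl)chromone | COc1cc2oc(CCc3ccccc3)cc(=O)c2cc1O[C@@H]1c2oc(CCc3ccccc3)cc(=O)c2[C@H](O)[C@@H](O)[C@@H]1O | target

## Step count and least certain steps

Total: 19 steps. Longest linear sequence: 17 steps from diol 1 (steps 1–6, 8–10, 12–19); steps 7 and 11 are side branches.

**Step 13 (key step).**
- What may go wrong: decomposition of the α-methoxyvinyl carbene before the alkyne is taken up, cyclisation without CO insertion, or over-oxidation of the very electron-rich phenol to a quinone during removal of the metal. The bulky alkoxy group slows the desired pathway.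
- Fallback (from 16, returning at 26): the ring is not grown but coupled. Commercial 5-bromo-2-hydroxy-4-methoxybenzaldehyde is silylated (iPr3SiCl, imidazole) to 5-bromo-4-methoxy-2-(triisopropylsilyloxy)benzaldehyde F1. F1 is converted with HC(OEt)3 and catalytic acid into its diethyl acetal F2. F2 is joined to alcohol 16 by palladium-catalysed C–O cross-coupling (Pd2(dba)3, a bulky di-tert-butyl biaryl phosphine, Cs2CO3, toluene, 90 °C) to give the silyl ether of the benzannulation product F3. Bu4NF buffered with AcOH then gives 26.

**Step 12.**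
- What may go wrong: slow capture of the thermally fragile acetoxycarbene by the hindered C8 hydroxyl, with transfer of the acetyl group to the alcohol or decomposition of the complex instead.
- Fallback (from 21 and 16, returning at 23): 21 is O-methylated with Me3OBF4 to pentacarbonyl[methoxy(1-methoxyvinyl)carbene]chromium F4. The methoxy group of F4 is exchanged for the alkoxy group of 16 under alkoxide catalysis (catalytic NaH, THF, methanol removed under reduced pressure) to give 23.

**Step 15.**
- What may go wrong: attack of the excess alkynylmagnesium reagent on the γ-pyranone (1,2- or 1,4-addition), or deprotonation at C8, competing with a slow addition to the phenoxide-deactivated aldehyde.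
- Fallback (from 27 and 9, returning at 29): alkyne 9 is iodinated (N-iodosuccinimide, AgNO3 cat., acetone) to 1-iodo-4-phenylbut-1-yne F5. F5 is added in excess to 27 as its alkynylchromium reagent (CrCl2, DMF, rt; Nozaki–Hiyama–Kishi-type alkynylation), a nucleophile that is selective for aldehydes and only weakly basic, giving 29.

**Step 8.**
- What may go wrong: enolisation towards C8 with epimerisation, or E1cB loss of the C5 ether from the C4a enolate.
- Fallback (from 6, returning at 13): bromide 6 undergoes bromine–lithium exchange (t-BuLi, THF, −78 °C) and the alkenyllithium is oxidised with Me3SiOOSiMe3 to the regiodefined trimethylsilyl enol ether F6. A Mukaiyama aldol of F6 with ynal 11 (BF3·OEt2, CH2Cl2, −78 °C) gives 13 without a basic ketone enolate.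

Further compounds
F1 | step 13 | 5-bromo-4-methoxy-2-(triisopropylsilyloxy)benzaldehyde | O=Cc1cc(Br)c(OC)cc1O[Si](C(C)C)(C(C)C)C(C)C
F2 | step 13 | 1-bromo-5-(diethoxymethyl)-2-methoxy-4-(triisopropylsilyloxy)benzene | CCOC(OCC)c1cc(Br)c(OC)cc1O[Si](C(C)C)(C(C)C)C(C)C
F3 | step 13 | triisopropylsilyl ether of phenol 26 | CCOC(OCC)c1cc(O[C@@H]2c3oc(CCc4ccccc4)cc(=O)c3[C@H](OCc5ccc6ccccc6c5)[C@@H](O[C@](C)(OC)[C@@](C)(OC)O7)[C@@H]27)c(OC)cc1O[Si](C(C)C)(C(C)C)C(C)C
F4 | step 12 | pentacarbonyl[methoxy(1-methoxyvinyl)carbene]chromium | C=C(OC)C(OC)=[Cr](=C=O)(=C=O)(=C=O)(=C=O)=C=O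
F5 | step 15 | 1-iodo-4-phenylbut-1-yne | IC#CCCc1ccccc1
F6 | step 8 | trimethylsilyl enol ether of ketone 8 (C4a=C8a) | CC(C)(C)[Si](C)(C)O[C@@H]1C(O[Si](C)(C)C)=C[C@H](OCc2ccc3ccccc3c2)[C@@H](O[C@](C)(OC)[C@@](C)(OC)O4)[C@@H]14
A1 | alternative 1 | 2-(2-phenylethyl)chromone | O=c1cc(CCc2ccccc2)oc2ccccc12
A2 | alternative 1 | (7S,8S)-7,8-dihydroxy-7,8-dihydro-2-(2-phenylethyl)chromone | O[C@@H]1c2oc(CCc3ccccc3)cc(=O)c2C=C[C@@H]1O
A3 | alternative 2 | 8,8-dimethoxy-2-(2-phenylethyl)-8H-chromene-4,7-dione | O=c1cc(CCc2ccccc2)oc2c1C=CC(=O)C2(OC)OC
A4 | alternative 2 | 5,6-epoxy-8,8-dimethoxy-2-(2-phenylethyl)-5,6-dihydro-8H-chromene-4,7-dione | O=c1cc(CCc2ccccc2)oc2c1[C@H]1O[C@H]1C(=O)C2(OC)OC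
A5 | alternative 3 | L-fucose (open-chain form) | O=C[C@@H](O)[C@H](O)[C@H](O)[C@@H](O)C
A6 | alternative 3 | 4-O-aryl-2,3-di-O-benzyl-6-deoxy-L-hexos-5-ulose (1,5-keto aldehyde) | COc1cc2oc(CCc3ccccc3)cc(=O)c2cc1O[C@H](C(C)=O)[C@@H](OCc1ccccc1)[C@H](OCc1ccccc1)C=O
A7 | alternative 3 | 2-aryloxy-3,4-bis(benzyloxy)-5-hydroxycyclohexanone | COc1cc2oc(CCc3ccccc3)cc(=O)c2cc1O[C@@H]1C(=O)C[C@H](O)[C@@H](OCc2ccccc2)[C@@H]1OCc1ccccc1
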